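The cyclobutane of IN0146 carries its two stereocentres on adjacent ring carbons: C-a bears the C(=CH2) carbon and C-b bears the 3-oxobutyl chain. Each of these exocyclic carbons can be traced back to a carboxyl carbon, so the ring bond C-a–C-b is the C2–C5 bond of 3,3-dimethyladipic acid. Oxidation of the bis-enolate of an open-chain adipoyl bis-imide joins the two α-carbons, closes the four-membered ring and sets both stereocentres trans in one operation, under the control of two (R)-4-benzyloxazolidinone auxiliaries. The precursor is the acyclic bis[(R)-4-benzyloxazolidinone] imide of 3,3-dimethyladipic acid. The two acyl groups are afterwards distinguished through the steric bias of the CMe2 group next to C-b.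

Key step: step 4

Remark: re-derivation from the target SMILES gives a trans ring with C-a S and C-b R; compound 8 has the same spatial arrangement (C-b stays R although the substituent ranks change), and no structure needed correction.
Remark: the precursor is kept as the bis-imide with two identical (R)-auxiliaries, because both then favour the same trans ring; the only refinement is operational (complete double enolisation before any oxidant is present).

Step 1
Reactants: 1 4,4-dimethylcyclohexanone
Product: 2 3,3-dimethylhexanedioic acid (3,3-dimethyladipic acid)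
Conditions: HNO3 (50% aq.), NH4VO3 (cat.), 55–60 °C
Reagents that add atoms: nitric acid, O[N+](=O)[O-]; water, O
Why: Vanadium-catalysed nitric acid oxidative cleavage of the C1–C2 bond of a cyclohexanone gives the adipic acid, the symmetric ketone can give only one diacid, and the quaternary carbon offers no C–H for over-oxidation.

Step 2
Reactants: 2 3,3-dimethylhexanedioic acid
Product: 3 3,3-dimethylhexanedioyl dichloride
Conditions: (COCl)2, DMF (cat.), CH2Cl2, 0 °C → rt
Reagents that add atoms: oxalyl chloride, O=C(Cl)C(Cl)=O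
Why: Acid chloride formation through the chloroiminium (Vilsmeier-type) catalyst is routine for adipic acids, and the crude dichloride is used after evaporation.

Step 3
Reactants: 3 3,3-dimethylhexanedioyl dichloride; 4 (R)-4-benzyloxazolidin-2-one
Product: 6 3,3'-(3,3-dimethylhexanedioyl)bis[(R)-4-benzyloxazolidin-2-one], via N-lithio oxazolidinone 5 (not isolated)
Conditions: 4 (2.1 equiv), n-BuLi, THF, −78 °C; then 3, −78 → 0 °C
Reagents that add atoms: none
Why: N-acylation of a lithiated oxazolidinone by an acid chloride is the standard imide synthesis; no stereocentre is formed and that of the auxiliary is not touched.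

Step 4
Reactants: 6 3,3'-(3,3-dimethylhexanedioyl)bis[(R)-4-benzyloxazolidin-2-one]
Product: 8 3,3'-[(1S,2R)-3,3-dimethylcyclobutane-1,2-dicarbonyl]bis[(R)-4-benzyloxazolidin-2-one], via dilithium bis-(Z)-enolate 7 (not isolated)
Conditions: LDA (2.3 equiv), THF, −78 °C, slow addition of 6 (final 0.01 M); then CuCl2 (2.5 equiv) in DMF, −78 → 0 °C
Reagents that add atoms: none
Why: LDA removes one α-proton from each acyl group to give the bis-(Z)-enolate 7, each enolate chelated to its oxazolidinone carbonyl; divalent copper (CuCl2) takes one electron from one enolate, the α-acyl radical adds to the carbon of the second enolate, and a second electron transfer to CuCl2 gives the 1,4-dicarbonyl product. The closest known reaction type is the intramolecular oxidative coupling of dianions of α,ω-diesters and α,ω-diacyl bis(oxazolidinones) to trans-cycloalkane-1,2-dicarbonyl compounds, of which a four-membered closure next to a quaternary carbon is a demanding case. The cyclobutane closes in a 4-exo-trig mode (the C5 radical onto the C2=C1 enolate, or the reverse), and the gem-dimethyl group at C3 pushes C2 and C5 together. Each new stereocentre is set by its own auxiliary, the bond forming on the enolate face opposite the benzyl group, which by the chelated Z-enolate alkylation model gives S at C-a and R at C-b; the two (R)-auxiliaries are therefore matched for the trans ring, whereas a cis ring would force one enolate to react on its shielded face. The step needs ring closure to outrun intermolecular coupling and both positions to be enolised before oxidant arrives: high dilution and the Thorpe–Ingold bias serve the first, and slow addition of 6 to excess LDA serves the second and also suppresses Dieckmann-type attack of a mono-enolate on the other imide.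

Step 5
Reactants: 8 3,3'-[(1S,2R)-3,3-dimethylcyclobutane-1,2-dicarbonyl]bis[(R)-4-benzyloxazolidin-2-one]
Product: 9 S-ethyl (1S,2R)-2-[(R)-4-benzyl-2-oxooxazolidine-3-carbonyl]-3,3-dimethylcyclobutane-1-carbothioate
Conditions: EtSH (1.5 equiv), n-BuLi (1.1 equiv), THF, −78 → 0 °C
Reagents that add atoms: ethanethiol, CCS (used as its lithium thiolate, [Li]SCC)
Why: Thiolate transacylation of an N-acyloxazolidinone (imide to thioester) takes place at the exocyclic carbonyl, and only the acyl group on C-a is accessible because the one on C-b has a cis methyl of the CMe2 group beside it; no bond to a stereocentre is broken and the trans arrangement is the stable one.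

Step 6
Reactants: 9 S-ethyl (1S,2R)-2-[(R)-4-benzyl-2-oxooxazolidine-3-carbonyl]-3,3-dimethylcyclobutane-1-carbothioate; 10 (3-bromopropoxy)(tert-butyl)dimethylsilane
Product: 12 (R)-4-benzyl-3-{(1R,4S)-4-[4-(tert-butyldimethylsilyloxy)butanoyl]-2,2-dimethylcyclobutane-1-carbonyl}oxazolidin-2-one, via alkylzinc bromide 11 (not isolated)
Conditions: 10, Zn dust, LiCl, THF, 50 °C; then 9, PdCl2(PPh3)2 (5 mol%), toluene/THF, rt
Reagents that add atoms: none
Why: Fukuyama coupling: zerovalent palladium, formed from PdCl2(PPh3)2 and the organozinc, inserts into the acyl–sulfur bond, and alkyl transfer from zinc followed by reductive elimination gives the ketone; the alkylzinc is too mild to add to the remaining imide, to the silyl ether or to the ketone formed.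

Step 7
Reactants: 12 (R)-4-benzyl-3-{(1R,4S)-4-[4-(tert-butyldimethylsilyloxy)butanoyl]-2,2-dimethylcyclobutane-1-carbonyl}oxazolidin-2-one
Product: 13 (R)-4-benzyl-3-{(1R,4S)-4-[5-(tert-butyldimethylsilyloxy)pent-1-en-2-yl]-2,2-dimethylcyclobutane-1-carbonyl}oxazolidin-2-one
Conditions: Zn, CH2Br2, TiCl4, THF/CH2Cl2, 0 °C → rt
Reagents that add atoms: dibromomethane, BrCBr
Why: Lombardo methylenation uses a non-basic geminal dimetal CH2 reagent that is selective for ketones over carboxylic acid derivatives, so the imide, the silyl ether and the enolisable ring centres should be left alone.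

Step 8
Reactants: 13 (R)-4-benzyl-3-{(1R,4S)-4-[5-(tert-butyldimethylsilyloxy)pent-1-en-2-yl]-2,2-dimethylcyclobutane-1-carbonyl}oxazolidin-2-one
Product: 14 {(1R,4S)-4-[5-(tert-butyldimethylsilyloxy)pent-1-en-2-yl]-2,2-dimethylcyclobutyl}methanol
Conditions: LiBH4, MeOH (2 equiv), THF, 0 °C → rt
Reagents that add atoms: none
Why: Reductive cleavage of an N-acyloxazolidinone by methanol-activated LiBH4 gives the primary alcohol and releases the auxiliary; the alkene and the silyl ether are inert and no stereocentre is touched.

Step 9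
Reactants: 14 {(1R,4S)-4-[5-(tert-butyldimethylsilyloxy)pent-1-en-2-yl]-2,2-dimethylcyclobutyl}methanol
Product: 15 (1R,4S)-4-[5-(tert-butyldimethylsilyloxy)pent-1-en-2-yl]-2,2-dimethylcyclobutane-1-carbaldehyde
Conditions: Dess–Martin periodinane, NaHCO3, CH2Cl2, 0 °C → rt
Reagents that add atoms: none
Why: Dess–Martin oxidation under buffered conditions gives the aldehyde without over-oxidation, and the ring carbon next to the aldehyde keeps the favoured trans arrangement.

Step 10
Reactants: 15 (1R,4S)-4-[5-(tert-butyldimethylsilyloxy)pent-1-en-2-yl]-2,2-dimethylcyclobutane-1-carbaldehyde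
Product: 16 (E)-4-{(1R,4S)-4-[5-(tert-butyldimethylsilyloxy)pent-1-en-2-yl]-2,2-dimethylcyclobutyl}but-3-en-2-one
Conditions: Ph3P=CHC(O)CH3, toluene, 90 °C
Reagents that add atoms: 1-(triphenylphosphoranylidene)propan-2-one, CC(=O)C=P(c1ccccc1)(c1ccccc1)c1ccccc1
Why: Wittig olefination with a stabilised acetonylidene ylide should give the E-enone, and the neutral conditions leave the α-stereocentre of the hindered aldehyde in place.

Step 11
Reactants: 16 (E)-4-{(1R,4S)-4-[5-(tert-butyldimethylsilyloxy)pent-1-en-2-yl]-2,2-dimethylcyclobutyl}but-3-en-2-one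
Product: 17 4-{(1R,4S)-4-[5-(tert-butyldimethylsilyloxy)pent-1-en-2-yl]-2,2-dimethylcyclobutyl}butan-2-one
Conditions: [(Ph3P)CuH]6, H2O, toluene, rt
Reagents that add atoms: none
Why: Copper hydride conjugate reduction delivers hydride to the β-carbon of the enone and water protonates the copper enolate, while the isolated 1,1-disubstituted alkene and the ketone carbonyl are not reduced.

Step 12
Reactants: 17 4-{(1R,4S)-4-[5-(tert-butyldimethylsilyloxy)pent-1-en-2-yl]-2,2-dimethylcyclobutyl}butan-2-one
Product: 18 4-[(1R,4S)-4-(5-hydroxypent-1-en-2-yl)-2,2-dimethylcyclobutyl]butan-2-one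
Conditions: HF·pyridine, pyridine, THF, 0 °C → rt
Reagents that add atoms: none
Why: Fluoride-driven desilylation of the primary silyl ether relies on the strong Si–F bond, and the buffered reagent avoids base-induced aldol chemistry of the methyl ketone.

Step 13
Reactants: 18 4-[(1R,4S)-4-(5-hydroxypent-1-en-2-yl)-2,2-dimethylcyclobutyl]butan-2-one; 19 linoleic acid
Product: 20 4-[(1S,2R)-3,3-dimethyl-2-(3-oxobutyl)cyclobutyl]pent-4-en-1-yl (9Z,12Z)-octadeca-9,12-dienoate (IN0146)
Conditions: 19, DCC, DMAP (cat.), CH2Cl2, 0 °C → rt, argon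
Reagents that add atoms: none
Why: Steglich esterification activates the acid as its O-acylisourea and DMAP transfers the acyl group to the primary alcohol under neutral conditions, which leave the Z,Z skipped diene, the ketone and the alkene unchanged.

Compound list
1 | 4,4-dimethylcyclohexanone | CC1(C)CCC(=O)CC1 | starting material
2 | 3,3-dimethylhexanedioic acid | OC(=O)CCC(C)(C)CC(=O)O | intermediate
3 | 3,3-dimethylhexanedioyl dichloride | O=C(Cl)CCC(C)(C)CC(=O)Cl | intermediate
4 | (R)-4-benzyloxazolidin-2-one | O=C1N[C@H](Cc2ccccc2)CO1 | starting material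
5 | N-lithio-(R)-4-benzyloxazolidin-2-one | [Li]N1[C@H](Cc2ccccc2)COC1=O | intermediate (not isolated)
6 | 3,3'-(3,3-dimethylhexanedioyl)bis[(R)-4-benzyloxazolidin-2-one] | O=C(CCC(C)(C)CC(=O)N1[C@H](Cc2ccccc2)COC1=O)N1[C@H](Cc2ccccc2)COC1=O | intermediate
7 | dilithium bis-(Z)-enolate of 6 | [Li]O/C(=C\CC(C)(C)/C=C(\O[Li])N1[C@H](Cc2ccccc2)COC1=O)N1[C@H](Cc2ccccc2)COC1=O | intermediate (not isolated)
8 | 3,3'-[(1S,2R)-3,3-dimethylcyclobutane-1,2-dicarbonyl]bis[(R)-4-benzyloxazolidin-2-one] (trans) | O=C(N2[C@H](Cc3ccccc3)COC2=O)[C@H]1CC(C)(C)[C@@H]1C(=O)N1[C@H](Cc2ccccc2)COC1=O | intermediate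
9 | S-ethyl (1S,2R)-2-[(R)-4-benzyl-2-oxooxazolidine-3-carbonyl]-3,3-dimethylcyclobutane-1-carbothioate | CCSC(=O)[C@H]1CC(C)(C)[C@@H]1C(=O)N1[C@H](Cc2ccccc2)COC1=O | intermediate
10 | (3-bromopropoxy)(tert-butyl)dimethylsilane | CC(C)(C)[Si](C)(C)OCCCBr | starting material
11 | [3-(tert-butyldimethylsilyloxy)propyl]zinc bromide | CC(C)(C)[Si](C)(C)OCCC[Zn]Br | intermediate (not isolated)
12 | (R)-4-benzyl-3-{(1R,4S)-4-[4-(tert-butyldimethylsilyloxy)butanoyl]-2,2-dimethylcyclobutane-1-carbonyl}oxazolidin-2-one | CC(C)(C)[Si](C)(C)OCCCC(=O)[C@H]1CC(C)(C)[C@@H]1C(=O)N1[C@H](Cc2ccccc2)COC1=O | intermediate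
13 | (R)-4-benzyl-3-{(1R,4S)-4-[5-(tert-butyldimethylsilyloxy)pent-1-en-2-yl]-2,2-dimethylcyclobutane-1-carbonyl}oxazolidin-2-one | C=C(CCCO[Si](C)(C)C(C)(C)C)[C@H]1CC(C)(C)[C@@H]1C(=O)N1[C@H](Cc2ccccc2)COC1=O | intermediate
14 | {(1R,4S)-4-[5-(tert-butyldimethylsilyloxy)pent-1-en-2-yl]-2,2-dimethylcyclobutyl}methanol | C=C(CCCO[Si](C)(C)C(C)(C)C)[C@H]1CC(C)(C)[C@@H]1CO | intermediate
15 | (1R,4S)-4-[5-(tert-butyldimethylsilyloxy)pent-1-en-2-yl]-2,2-dimethylcyclobutane-1-carbaldehyde | C=C(CCCO[Si](C)(C)C(C)(C)C)[C@H]1CC(C)(C)[C@@H]1C=O | intermediate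
16 | (E)-4-{(1R,4S)-4-[5-(tert-butyldimethylsilyloxy)pent-1-en-2-yl]-2,2-dimethylcyclobutyl}but-3-en-2-one | C=C(CCCO[Si](C)(C)C(C)(C)C)[C@H]1CC(C)(C)[C@@H]1/C=C/C(C)=O | intermediate
17 | 4-{(1R,4S)-4-[5-(tert-butyldimethylsilyloxy)pent-1-en-2-yl]-2,2-dimethylcyclobutyl}butan-2-one | C=C(CCCO[Si](C)(C)C(C)(C)C)[C@H]1CC(C)(C)[C@@H]1CCC(C)=O | intermediate
18 | 4-[(1R,4S)-4-(5-hydroxypent-1-en-2-yl)-2,2-dimethylcyclobutyl]butan-2-one | C=C(CCCO)[C@H]1CC(C)(C)[C@@H]1CCC(C)=O | intermediate
19 | linoleic acid, (9Z,12Z)-octadeca-9,12-dienoic acid | CCCCC/C=C\C/C=C\CCCCCCCC(=O)O | starting material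
20 | IN0146, 4-[(1S,2R)-3,3-dimethyl-2-(3-oxobutyl)cyclobutyl]pent-4-en-1-yl (9Z,12Z)-octadeca-9,12-dienoate | C=C(CCCOC(=O)CCCCCCC/C=C\C/C=C\CCCCC)[C@H]1CC(C)(C)[C@@H]1CCC(C)=O | target

Total step count: 13.
Longest linear sequence: 13 steps (1 → 20). The alkylzinc reagent 11 is generated inside step 6, and 4, 10 and 19 are used as purchased.

Steps most likely to fail

Step 4. The ring closure may lose to intermolecular coupling and give oligomers, an enolate may be α-chlorinated by CuCl2, or a bond may form on a shielded enolate face and give the cis ring or the wrong trans enantiomer. The fallback gives up building the ring. It does not start from a numbered compound of the route: it sets out from commercial (−)-β-caryophyllene F1, whose ring-fusion carbons are already C-b and C-a in the required (1R,9S) configuration, and it comes back at 18. Ozonolysis confined to the strained endocyclic trisubstituted alkene (O3, 1.0 equiv, CH2Cl2/MeOH, −78 °C; Me2S) should leave the exocyclic methylene and give the keto aldehyde 4-[(1S,2R)-3,3-dimethyl-2-(3-oxobutyl)cyclobutyl]pent-4-enal F2. NaBH(OAc)3 (THF, rt) should then reduce only the aldehyde and deliver 18, which is esterified as in step 13.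

Step 5. The thiolate may fail to discriminate between the two imides, giving double cleavage or attack at the acyl group on C-b. The fallback sets out from 8 and comes back at 15. Both auxiliaries are removed with excess EtSLi (THF, rt) to give S,S'-diethyl (1S,2R)-3,3-dimethylcyclobutane-1,2-bis(carbothioate) F3, and the choice between the two acyl groups is moved to the palladium-catalysed coupling, where oxidative addition into the acyl–sulfur bond beside CMe2 should be much slower. One equivalent of 11 with PdCl2(PPh3)2 should give S-ethyl (1R,4S)-4-[4-(tert-butyldimethylsilyloxy)butanoyl]-2,2-dimethylcyclobutane-1-carbothioate F4. Methylenation with Zn/CH2Br2/TiCl4 should give S-ethyl (1R,4S)-4-[5-(tert-butyldimethylsilyloxy)pent-1-en-2-yl]-2,2-dimethylcyclobutane-1-carbothioate F5, and i-Bu2AlH (CH2Cl2, −78 °C) reduces the remaining thioester directly to aldehyde 15, so that step 8 is bypassed as well.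

Step 8. Hydride may attack the ring carbonyl of the oxazolidinone instead of the shielded acyl carbonyl and open the auxiliary to a hydroxy amide, or the reduction may stall. The fallback sets out from 13 and comes back at 14. LiOH/H2O2 (THF/H2O, 0 °C), whose hydroperoxide anion attacks the acyl carbonyl even of hindered imides, should give (1R,4S)-4-[5-(tert-butyldimethylsilyloxy)pent-1-en-2-yl]-2,2-dimethylcyclobutane-1-carboxylic acid F6, and LiAlH4 (THF, 0 °C) then reduces the acid to 14 without touching the alkene or the silyl ether.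

Further compounds
F1 | step 4 | (−)-β-caryophyllene, (1R,4E,9S)-4,11,11-trimethyl-8-methylidenebicyclo[7.2.0]undec-4-ene (commercial starting point of the fallback) | C/C1=C\CCC(=C)[C@H]2CC(C)(C)[C@@H]2CC1
F2 | step 4 | 4-[(1S,2R)-3,3-dimethyl-2-(3-oxobutyl)cyclobutyl]pent-4-enal | C=C(CCC=O)[C@H]1CC(C)(C)[C@@H]1CCC(C)=O
F3 | step 5 | S,S'-diethyl (1S,2R)-3,3-dimethylcyclobutane-1,2-bis(carbothioate) | CCSC(=O)[C@H]1CC(C)(C)[C@@H]1C(=O)SCC
F4 | step 5 | S-ethyl (1R,4S)-4-[4-(tert-butyldimethylsilyloxy)butanoyl]-2,2-dimethylcyclobutane-1-carbothioate | CC(C)(C)[Si](C)(C)OCCCC(=O)[C@H]1CC(C)(C)[C@@H]1C(=O)SCC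
F5 | step 5 | S-ethyl (1R,4S)-4-[5-(tert-butyldimethylsilyloxy)pent-1-en-2-yl]-2,2-dimethylcyclobutane-1-carbothioate | C=C(CCCO[Si](C)(C)C(C)(C)C)[C@H]1CC(C)(C)[C@@H]1C(=O)SCC
F6 | step 8 | (1R,4S)-4-[5-(tert-butyldimethylsilyloxy)pent-1-en-2-yl]-2,2-dimethylcyclobutane-1-carboxylic acid | C=C(CCCO[Si](C)(C)C(C)(C)C)[C@H]1CC(C)(C)[C@@H]1C(=O)O
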